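**Plan**
- Retrosynthesis: the C6 acetate and the C15 methyl are removed first (acylation; methyl addition to a C4 ketone). Ring B is then cut at C9–C10 and C5–C6 in a single [4+2] event after a C7=C8 double bond is put back, and C1–Br is traced to an allylic alcohol by SN2.
- Enabling feature: in ring B the oxygen-bearing C6 sits next to C5, C5 is alpha to C4 (a latent carbonyl), and the quaternary C10 is beta to C4. This is the "ortho" adduct pattern of a 1-oxygenated buta-1,3-diene (C6–C7–C8–C9) with the C5=C10 bond of a 3-methylcyclohex-2-enone (ring A), and C1–Br is allylic to that bond before the event.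
- Forward: ring A comes from dearomatization of 4-methoxy-2-methylphenol (quinone monoketal, partial hydrogenation, CBS reduction, Appel bromination). Ring B is then closed on it by a Lewis acid Diels–Alder reaction with a 2-isopropyl-1-silyloxydiene.
- Stereochemistry: absolute configuration from the CBS reduction (C1, inverted in the Appel step); C10 by addition anti to C1–Br; C6 by the endo rule; C5 by epimerization to the trans-decalin; C7 by hydroxyl-directed hydrogenation; C4 by equatorial, alkoxide-assisted methyl delivery.
- Helpers taken out later: the C4 ketone (becomes the carbinol), the C7=C8 bond (hydrogenated) and the TBS group (cleaved).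

Key step: step 8

Remark: eudesmane numbering is used for the bicyclic compounds (C1 = CHBr, C4 = carbinol carbon, C5/C10 = ring fusion, C6 = O-bearing, C7 = isopropyl-bearing, C15 = methyl on C4; ring A = C1–C5 and C10, ring B = C5–C10; beta = face of the C10 methyl). Compounds 1, 7, 8 and 10 are taken as commercial.

**Step 1**
Reactants: 1 4-methoxy-2-methylphenol
Product: 2 4,4-dimethoxy-2-methylcyclohexa-2,5-dien-1-one
Conditions: PhI(OAc)2 (1.1 equiv), MeOH, 0 °C
Reagents that add atoms: methanol, CO
Why: Oxidative dearomatization of a para-alkoxyphenol with a hypervalent iodine reagent (quinone monoketal formation) traps the phenoxonium ion at the methoxy-bearing carbon with methanol, and no stereocentre is formed.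

**Step 2**
Reactants: 2 4,4-dimethoxy-2-methylcyclohexa-2,5-dien-1-one
Product: 3 4,4-dimethoxy-2-methylcyclohex-2-en-1-one
Conditions: H2 (1 atm), RhCl(PPh3)3 (5 mol%), toluene/EtOH, 23 °C
Reagents that add atoms: none
Why: Homogeneous hydrogenation with RhCl(PPh3)3 should reduce the cis-disubstituted double bond of a cross-conjugated dienone well before the methyl-bearing trisubstituted one (as in the partial hydrogenation of steroidal 1,4-dien-3-ones), and the neutral medium avoids loss of methanol and rearomatization.

**Step 3**
Reactants: 3 4,4-dimethoxy-2-methylcyclohex-2-en-1-one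
Product: 5 (S)-4-hydroxy-3-methylcyclohex-2-en-1-one, via (S)-4,4-dimethoxy-2-methylcyclohex-2-en-1-ol 4 (not isolated)
Conditions: (R)-2-methyl-CBS-oxazaborolidine (0.1 equiv), BH3·SMe2 (0.7 equiv), THF, −20 °C; MeOH quench; then 1 M aq. HCl, THF, 0 °C
Reagents that add atoms: water, O
Why: CBS reduction of a 2-substituted cyclohexenone, with the methyl-bearing alkenyl carbon acting as the large group, should set the carbinol centre as (S), and the acidic work-up hydrolyses the allylic dimethyl ketal through its conjugated oxocarbenium ion faster than the allylic alcohol can ionize.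

**Step 4**
Reactants: 5 (S)-4-hydroxy-3-methylcyclohex-2-en-1-one
Product: 6 (R)-4-bromo-3-methylcyclohex-2-en-1-one
Conditions: CBr4 (1.2 equiv), PPh3 (1.2 equiv), CH2Cl2, −30 → 0 °C; used at once
Reagents that add atoms: carbon tetrabromide, BrC(Br)(Br)Br
Why: In this Appel reaction bromide displaces the alkoxyphosphonium group by SN2 with inversion at a carbon that is still allylic and not yet neopentyl, so the (S)-alcohol should give the (R)-bromide, and the carbonyl-deactivated allyl system disfavours SN1 and SN2′ pathways.

**Step 5**
Reactants: 7 3-methylbutanal; 8 cyclohexylamine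
Product: 9 (E)-N-cyclohexyl-3-methylbutan-1-imine
Conditions: MgSO4, Et2O, 0 → 23 °C
Reagents that add atoms: none
Why: Condensation of an aldehyde with a primary amine gives the aldimine, which serves as the non-self-condensing enolate equivalent for the next step.

**Step 6**
Reactants: 9 (E)-N-cyclohexyl-3-methylbutan-1-imine; 10 acetaldehyde
Product: 12 (2E)-2-(propan-2-yl)but-2-enal, via 4-(cyclohexylimino)-3-(propan-2-yl)butan-2-ol 11 (not isolated)
Conditions: LiN(iPr)2 (LDA, commercial solution, 1.05 equiv), THF, −78 °C; 10, −78 °C; then 2 M aq. HCl, 40 °C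
Reagents that add atoms: water, O
Why: In this directed aldol condensation the lithiated aldimine adds to acetaldehyde without self-condensation, and acid hydrolysis of the beta-hydroxy imine with dehydration should give the conjugated (E)-enal as the thermodynamic isomer, both aldol stereocentres being erased.

**Step 7**
Reactants: 12 (2E)-2-(propan-2-yl)but-2-enal
Product: 13 tert-butyl(dimethyl){[(1E)-2-(propan-2-yl)buta-1,3-dien-1-yl]oxy}silane
Conditions: TBSOTf (1.1 equiv), Et3N (1.5 equiv), Et2O, 0 °C
Reagents that add atoms: tert-butyldimethylsilyl trifluoromethanesulfonate, CC(C)(C)[Si](C)(C)OS(=O)(=O)C(F)(F)F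
Why: O-silylation of the enal and gamma-deprotonation (silyl dienol ether formation) through the s-trans conformer should place the silyloxy group trans to the vinyl group and give the (1E)-diene, and any (1Z) isomer is inert in the cycloaddition.

**Step 8**
Reactants: 6 (R)-4-bromo-3-methylcyclohex-2-en-1-one; 13 tert-butyl(dimethyl){[(1E)-2-(propan-2-yl)buta-1,3-dien-1-yl]oxy}silane
Product: 14 1β-bromo-6α-[(tert-butyldimethylsilyl)oxy]-15-nor-5β-eudesm-7-en-4-one (cis-fused adduct)
Conditions: 13 (2 equiv), Me2AlNTf2 (0.3 equiv, preformed from AlMe3 and HNTf2), CH2Cl2, −78 → −20 °C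
Reagents that add atoms: none
Why: Coordination of the halide-free Lewis acid to the C4 carbonyl of 6 lowers the LUMO of the C5=C10 bond, and the (1E)-silyloxydiene adds in a concerted but asynchronous [4+2] cycloaddition in which the unsubstituted, most nucleophilic terminus C9 bonds to the beta carbon C10 and the oxygenated terminus C6 closes onto the alpha carbon C5 ("ortho" orientation). The closest known reaction type is the Lewis acid-catalysed Diels–Alder reaction of 3-methylcyclohex-2-enones and other beta,beta-disubstituted enones with silyloxydienes, which builds quaternary ring-fusion carbons. Ring B is the only ring closed, by intermolecular [4+2] cycloaddition that is suprafacial on both partners, with ring A carried intact as the dienophile. C10 is set by approach of the diene anti to the allylic C1–Br bond, which allylic strain with the C10 methyl holds pseudo-axial; C5 follows from suprafacial addition (hydrogen cis to the C10 methyl, a cis ring fusion that step 9 corrects); C6 is set by the endo transition state (ring A carbonyl under the diene) together with the (1E) geometry of the dienol ether, which puts the silyloxy group alpha. The step needs regio-, facial and endo selectivity and must outrun loss of HBr from 6: the partners are polarity-matched (1-oxygenated diene with an enone), the hindered beta carbon meets the unhindered CH2 terminus, and a Lewis acid without nucleophilic halide at low temperature should leave the allylic bromide untouched.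

**Step 9**
Reactants: 14 1β-bromo-6α-[(tert-butyldimethylsilyl)oxy]-15-nor-5β-eudesm-7-en-4-one
Product: 15 1β-bromo-6α-[(tert-butyldimethylsilyl)oxy]-15-nor-5α-eudesm-7-en-4-one (trans-fused)
Conditions: DBU (0.3 equiv), CH2Cl2, 23 °C
Reagents that add atoms: none
Why: Base-mediated epimerization through the C4 enolate should convert the cis-fused ketone into the more stable trans-fused one (bromine equatorial, no axial ring A bond on ring B) with reprotonation at C5 from the alpha face away from the angular methyl, while the pseudo-equatorial C6–O bond lies near the enolate plane and is poorly aligned for beta-elimination.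

**Step 10**
Reactants: 15 1β-bromo-6α-[(tert-butyldimethylsilyl)oxy]-15-nor-5α-eudesm-7-en-4-one
Product: 16 1β-bromo-6α-hydroxy-15-nor-5α-eudesm-7-en-4-one
Conditions: HF·pyridine, pyridine, THF, 0 → 23 °C
Reagents that add atoms: none
Why: Fluoride cleavage of the secondary TBS ether under buffered, weakly acidic conditions should neither dehydrate or retro-aldolize the beta-hydroxy ketone nor disturb the secondary bromide.

**Step 11**
Reactants: 16 1β-bromo-6α-hydroxy-15-nor-5α-eudesm-7-en-4-one
Product: 17 1β-bromo-6α-hydroxy-15-nor-5α,7αH-eudesman-4-one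
Conditions: H2 (1 atm), [Ir(cod)(PCy3)(py)]PF6 (5 mol%), CH2Cl2, 0 → 23 °C
Reagents that add atoms: none
Why: In this hydroxyl-directed homogeneous hydrogenation the allylic C6 hydroxyl binds the cationic iridium catalyst and delivers H2 to the alpha face of the trisubstituted C7=C8 bond, which is also the face away from the angular methyl, so H7 should be alpha and the isopropyl group beta and equatorial.

**Step 12**
Reactants: 17 1β-bromo-6α-hydroxy-15-nor-5α,7αH-eudesman-4-one
Product: 18 1β-bromo-5α,7αH-eudesmane-4β,6α-diol
Conditions: MeMgBr (4 equiv), CH2Cl2/Et2O, −78 → −20 °C; sat. aq. NH4Cl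
Reagents that add atoms: methylmagnesium bromide, C[Mg]Br
Why: In this Grignard addition to a cyclohexanone the C10 methyl is 1,3-diaxial to the beta (axial) trajectory at C4 and the magnesium alkoxide of the peri C6 hydroxyl sits on the alpha face and chelates the carbonyl, so methyl should be delivered equatorially from the alpha face to give the axial 4β-hydroxyl and the equatorial 4α-methyl.

**Step 13**
Reactants: 18 1β-bromo-5α,7αH-eudesmane-4β,6α-diol
Product: 19 (1R,4S,5S,6S,7S,10R)-1-bromo-4-hydroxyeudesman-6-yl acetate (target)
Conditions: Ac2O (1.5 equiv), pyridine, DMAP (0.1 equiv), CH2Cl2, 0 → 23 °C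
Reagents that add atoms: acetic anhydride, CC(=O)OC(C)=O
Why: DMAP-catalysed acylation should take the secondary C6 hydroxyl only, because the tertiary C4 hydroxyl is axial and 1,3-diaxial to the angular methyl and does not acylate under these conditions.

**Compound list**
1 | 4-methoxy-2-methylphenol | COc1ccc(O)c(C)c1 | starting material
2 | 4,4-dimethoxy-2-methylcyclohexa-2,5-dien-1-one | COC1(OC)C=CC(=O)C(C)=C1 | intermediate
3 | 4,4-dimethoxy-2-methylcyclohex-2-en-1-one | COC1(OC)CCC(=O)C(C)=C1 | intermediate
4 | (S)-4,4-dimethoxy-2-methylcyclohex-2-en-1-ol (not isolated) | CC1=CC(OC)(OC)CC[C@@H]1O | intermediate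
5 | (S)-4-hydroxy-3-methylcyclohex-2-en-1-one | O=C1C=C(C)[C@@H](O)CC1 | intermediate
6 | (R)-4-bromo-3-methylcyclohex-2-en-1-one | O=C1C=C(C)[C@H](Br)CC1 | intermediate
7 | 3-methylbutanal | CC(C)CC=O | starting material
8 | cyclohexylamine | NC1CCCCC1 | starting material
9 | (E)-N-cyclohexyl-3-methylbutan-1-imine | CC(C)C/C=N/C1CCCCC1 | intermediate
10 | acetaldehyde | CC=O | starting material
11 | 4-(cyclohexylimino)-3-(propan-2-yl)butan-2-ol (diastereomer mixture, not isolated) | CC(O)C(C(C)C)C=NC1CCCCC1 | intermediate
12 | (2E)-2-(propan-2-yl)but-2-enal | C/C=C(/C=O)C(C)C | intermediate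
13 | tert-butyl(dimethyl){[(1E)-2-(propan-2-yl)buta-1,3-dien-1-yl]oxy}silane | C=C/C(C(C)C)=C/O[Si](C)(C)C(C)(C)C | intermediate
14 | 1β-bromo-6α-[(tert-butyldimethylsilyl)oxy]-15-nor-5β-eudesm-7-en-4-one (cis-fused; H5 and C10 methyl cis) | CC(C)(C)[Si](C)(C)O[C@@H]1[C@H]2[C@@](C)(CC=C1C(C)C)[C@H](Br)CCC2=O | intermediate
15 | 1β-bromo-6α-[(tert-butyldimethylsilyl)oxy]-15-nor-5α-eudesm-7-en-4-one (trans-fused) | CC(C)(C)[Si](C)(C)O[C@@H]1[C@@H]2[C@@](C)(CC=C1C(C)C)[C@H](Br)CCC2=O | intermediate
16 | 1β-bromo-6α-hydroxy-15-nor-5α-eudesm-7-en-4-one | O[C@@H]1[C@@H]2[C@@](C)(CC=C1C(C)C)[C@H](Br)CCC2=O | intermediate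
17 | 1β-bromo-6α-hydroxy-15-nor-5α,7αH-eudesman-4-one | O[C@@H]1[C@@H]2[C@@](C)(CC[C@H]1C(C)C)[C@H](Br)CCC2=O | intermediate
18 | 1β-bromo-5α,7αH-eudesmane-4β,6α-diol | O[C@@H]1[C@@H]2[C@@](C)(CC[C@H]1C(C)C)[C@H](Br)CC[C@]2(C)O | intermediate
19 | (1R,4S,5S,6S,7S,10R)-1-bromo-4-hydroxyeudesman-6-yl acetate (6α-acetoxy-1β-bromo-5α,7αH-eudesman-4β-ol) | CC(=O)O[C@@H]1[C@@H]2[C@@](C)(CC[C@H]1C(C)C)[C@H](Br)CC[C@]2(C)O | target

**Step count and risks**
Total step count: 13. Longest linear sequence: 10 steps (steps 1–4 and 8–13); the diene branch (steps 5–7) joins at step 8.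

Steps most likely to fail:

1. Step 8 (key cycloaddition). The silyl dienol ether may be consumed by protodesilylation or open-chain vinylogous Michael addition before the hindered beta carbon of 6 reacts. The dienophile may lose HBr and aromatize, and endo or facial selectivity may leak. The fallback changes the activation mode to a cationic dienophile; it sets out from 6 (with 13) and comes back at 14. Enone 6 is ketalized under conditions that do not move the double bond (1,2-bis(trimethylsilyloxy)ethane, TMSOTf cat., CH2Cl2, −78 °C) to (R)-8-bromo-7-methyl-1,4-dioxaspiro[4.5]dec-6-ene F1. TMSOTf (cat., −78 °C) then opens the dioxolane to a 2-alkoxyallyl cation, a much stronger dienophile, which should take up 13 in an ionic Diels–Alder reaction (C9–C10 bond first, closure of C5 onto the silyloxocarbenium carbon C6, dioxolane re-closed, same anti-to-bromine approach). This gives 1β-bromo-6α-[(tert-butyldimethylsilyl)oxy]-4,4-(ethylenedioxy)-15-nor-5β-eudesm-7-ene F2, and PPTS in wet acetone should release 14.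

2. Step 4 (allylic bromide). Enantiomeric purity may erode through bromide–bromide exchange at the activated allylic carbon during or after the substitution, and HBr may be lost with aromatization.

3. Step 9 (ring-fusion epimerization). The C6 silyloxy group may be lost from the enolate by beta-elimination, or the equilibrium may stop short of the trans-fused ketone. The fallback replaces equilibration by kinetic protonation of an enol ether, with no free enolate; it sets out from 14 and comes back at 15. TMSOTf/Et3N (CH2Cl2, 0 → 23 °C, equilibrating conditions) should give the more substituted C4=C5 trimethylsilyl enol ether, 1β-bromo-6α-[(tert-butyldimethylsilyl)oxy]-4-[(trimethylsilyl)oxy]-15-nor-eudesma-4,7-diene F3. Anhydrous HCl (1 equiv, CH2Cl2, −78 °C) should protonate C5 from the alpha face, away from the angular methyl, and give 15. Any C3=C4 regioisomer returns 14 and is recycled.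

**Further compounds**
F1 | step 8 | (R)-8-bromo-7-methyl-1,4-dioxaspiro[4.5]dec-6-ene | C12(OCCO1)C=C(C)[C@H](Br)CC2
F2 | step 8 | 1β-bromo-6α-[(tert-butyldimethylsilyl)oxy]-4,4-(ethylenedioxy)-15-nor-5β-eudesm-7-ene | CC(C)(C)[Si](C)(C)O[C@@H]1[C@H]2[C@@](C)(CC=C1C(C)C)[C@H](Br)CCC23OCCO3
F3 | step 9 | 1β-bromo-6α-[(tert-butyldimethylsilyl)oxy]-4-[(trimethylsilyl)oxy]-15-nor-eudesma-4,7-diene | CC(C)(C)[Si](C)(C)O[C@@H]1C2=C(O[Si](C)(C)C)CC[C@@H](Br)[C@]2(C)CC=C1C(C)C
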